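**Plan**
- Cut 1: the mid-chain C5'–C6' bond of the decamethylene tether (C1' on the salicylate ring, C10' on the phenyl ring). Both atoms are plain CH2 groups in an unbranched, heteroatom-free chain, so C5' can be the terminus of a C4'=C5' alkene that takes boron by hydroboration, and C6' can be the primary bromide carbon of purchased (5-bromopentyl)benzene.
- Cut 2: the two neighbouring ring bonds, ring C6–C1' and ring C1–CO2H. The benzene ring is 1,2,3-trisubstituted with oxygen at C2, which is the pattern 3-methoxybenzyne gives when a carbon nucleophile and a carboxyl electrophile add across its triple bond.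
- Forward order: an aryne three-component coupling sets the ring pattern and attaches a pent-4-enyl arm (step 1). A one-pot hydroboration / sp3–sp3 Suzuki coupling then joins the two C5 halves (step 2). One Lewis-acid step removes the O-methyl and tert-butyl helpers (step 3).
- Stereochemistry: the target has no stereocentre and no alkene geometry, so nothing has to be set.

Key step: step 2

Remark: the structure is achiral; acid and phenol are carried as tert-butyl ester and methyl ether until the last step.

**Step 1**
Reactants: 1 5-bromopent-1-ene; 2 1-fluoro-3-methoxybenzene (3-fluoroanisole)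
Product: 7 tert-butyl 2-methoxy-6-(pent-4-en-1-yl)benzoate, via pent-4-en-1-yllithium 3 (not isolated), via (2-fluoro-6-methoxyphenyl)lithium 4 (not isolated), via 3-methoxybenzyne 5 (not isolated), via [2-methoxy-6-(pent-4-en-1-yl)phenyl]lithium 6 (not isolated)
Conditions: 1 (2.2 equiv), Li wire (1% Na), Et2O, −15 → 0 °C; add 2 (1.0 equiv), THF, −78 °C → rt; recool to −78 °C, Boc2O, → rt; H2O work-up
Reagents that add atoms: di-tert-butyl dicarbonate (Boc2O), CC(C)(C)OC(=O)OC(=O)OC(C)(C)C
Why: One equivalent of 3 lithiates 2 between F and OMe, LiF is lost to give 3-methoxybenzyne, and the second equivalent of 3 adds at the aryne carbon meta to OMe (the flatter, more electrophilic terminus, leaving the aryllithium next to the inductively stabilising, chelating oxygen), after which Boc2O C-acylates that position; this is an aryne three-component coupling (organolithium addition to a 3-alkoxyaryne with electrophilic trapping).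

**Step 2**
Reactants: 7 tert-butyl 2-methoxy-6-(pent-4-en-1-yl)benzoate; 8 (5-bromopentyl)benzene
Product: 10 tert-butyl 2-methoxy-6-(10-phenyldecyl)benzoate, via tert-butyl 2-[5-(9-borabicyclo[3.3.1]nonan-9-yl)pentyl]-6-methoxybenzoate 9 (not isolated)
Conditions: 9-BBN (0.5 M in THF, 1.05 equiv), 0 °C → rt; then 8 (1.2 equiv), Pd(OAc)2 (4 mol%), PCy3 (8 mol%), K3PO4·H2O (1.5 equiv), THF, rt
Reagents that add atoms: none
Why: 9-BBN adds across the terminal C4'=C5' alkene of 7 in a four-centre syn, anti-Markovnikov sense so that boron sits on the terminal carbon C5', and K3PO4·H2O converts the resulting B-alkyl-9-BBN 9 into a hydroxyborate. Electron-rich Pd(0)/PCy3 oxidatively adds the primary C–Br bond of 8 in an SN2-like manner, the primary alkyl group of the borate (not the secondary bicyclic B–C bonds) transmetalates, and reductive elimination forms the C5'–C6' bond directly at the alkane oxidation level. The closest known reaction type is the room-temperature Pd/trialkylphosphine-catalysed B-alkyl Suzuki–Miyaura coupling of unactivated primary alkyl bromides bearing β-hydrogens with alkyl-9-BBN reagents. No ring is closed and no stereocentre is created. The selectivities needed are terminal regioselectivity in the hydroboration, secured by the bulk of 9-BBN at a monosubstituted alkene; chemoselectivity for the alkene over the ester, secured by the mildness of 9-BBN and the doubly ortho-flanked tert-butyl ester; and coupling in preference to β-hydride elimination, secured by the bulky electron-rich PCy3 ligand at room temperature.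

**Step 3**
Reactants: 10 tert-butyl 2-methoxy-6-(10-phenyldecyl)benzoate
Product: 11 2-hydroxy-6-(10-phenyldecyl)benzoic acid
Conditions: BBr3 (3.5 equiv), CH2Cl2, −78 → 0 °C; then H2O
Reagents that add atoms: none
Why: BBr3 binds the ester carbonyl and the ortho methoxy oxygen, the tert-butyl group leaves as its cation and is captured as the bromide, bromide attacks the O-methyl carbon in an SN2 step, and hydrolysis of the boron chelate should release the salicylic acid; this is a BBr3 dealkylation of an aryl methyl ether with concurrent tert-butyl ester cleavage.

**Compound list**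
1 | 5-bromopent-1-ene | C=CCCCBr | starting material
2 | 1-fluoro-3-methoxybenzene (3-fluoroanisole) | COc1cccc(F)c1 | starting material
3 | pent-4-en-1-yllithium (not isolated) | [Li]CCCC=C | intermediate
4 | (2-fluoro-6-methoxyphenyl)lithium (not isolated) | COc1cccc(F)c1[Li] | intermediate
5 | 3-methoxybenzyne (1,2-didehydro-3-methoxybenzene, not isolated) | COC1=CC=CC#C1 | intermediate
6 | [2-methoxy-6-(pent-4-en-1-yl)phenyl]lithium (not isolated) | COc1cccc(CCCC=C)c1[Li] | intermediate
7 | tert-butyl 2-methoxy-6-(pent-4-en-1-yl)benzoate | COc1cccc(CCCC=C)c1C(=O)OC(C)(C)C | intermediate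
8 | (5-bromopentyl)benzene | BrCCCCCc1ccccc1 | starting material
9 | tert-butyl 2-[5-(9-borabicyclo[3.3.1]nonan-9-yl)pentyl]-6-methoxybenzoate (not isolated) | COc1cccc(CCCCCB2C3CCCC2CCC3)c1C(=O)OC(C)(C)C | intermediate
10 | tert-butyl 2-methoxy-6-(10-phenyldecyl)benzoate | COc1cccc(CCCCCCCCCCc2ccccc2)c1C(=O)OC(C)(C)C | intermediate
11 | 2-hydroxy-6-(10-phenyldecyl)benzoic acid | O=C(O)c1c(O)cccc1CCCCCCCCCCc1ccccc1 | target

**Step count and risks**
Total step count: 3. Longest linear sequence: 3 steps (1 + 2 → 7 → 10 → 11); 8 is purchased.

Steps most likely to fail:

1. Step 1. The aryllithium 4 may add to the aryne in competition with 3 (biaryl formation), and C-acylation of the doubly ortho-flanked aryllithium 6 may be incomplete. The fallback sets out from 1 and returns at 7, replacing the aryne event by a cross-coupling on a ring that already carries the 1,2,3-pattern. Purchased 2-bromo-6-methoxybenzoic acid F1 would be esterified with Boc2O/DMAP in t-BuOH to tert-butyl 2-bromo-6-methoxybenzoate F2. Compound 1 would be converted with activated zinc dust and LiCl in THF into pent-4-en-1-ylzinc bromide F3. A Negishi coupling of F2 with F3 (Pd(OAc)2/SPhos, THF, 40 °C) should then give 7.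

2. Step 2. β-Hydride elimination from the alkylpalladium intermediate, or protodeboronation of 9, may consume the partners without coupling. The fallback sets out from 7 (with 8) and returns at 10, forming the same bond by a copper-catalysed Grignard displacement. Hydroboration–oxidation of 7 (9-BBN, then NaOH/H2O2) would give tert-butyl 2-(5-hydroxypentyl)-6-methoxybenzoate F4. Tosylation (TsCl, Et3N, DMAP, CH2Cl2) would give tert-butyl 2-methoxy-6-[5-(tosyloxy)pentyl]benzoate F5. Compound 8 with magnesium in THF would give (5-phenylpentyl)magnesium bromide F6, and a Kochi-type coupling of F5 with F6 (Li2CuCl4 cat., THF, −20 → 0 °C) should give 10; the hindered tert-butyl ester is expected to survive.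

3. Step 3. The tert-butyl cation released under Lewis-acid conditions may alkylate the terminal phenyl ring, or O-demethylation may stop short. The fallback sets out from 10 and returns at 11 in two separate, cation-free or scavenged operations. Acidolysis with TFA/Et3SiH in CH2Cl2 would give 2-methoxy-6-(10-phenyldecyl)benzoic acid F7. Nucleophilic demethylation with sodium ethanethiolate in DMF at 120 °C, followed by acidification, should give 11.

**Further compounds**
F1 | step 1 | 2-bromo-6-methoxybenzoic acid (purchased) | COc1cccc(Br)c1C(=O)O
F2 | step 1 | tert-butyl 2-bromo-6-methoxybenzoate | COc1cccc(Br)c1C(=O)OC(C)(C)C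
F3 | step 1 | pent-4-en-1-ylzinc bromide | Br[Zn]CCCC=C
F4 | step 2 | tert-butyl 2-(5-hydroxypentyl)-6-methoxybenzoate | COc1cccc(CCCCCO)c1C(=O)OC(C)(C)C
F5 | step 2 | tert-butyl 2-methoxy-6-[5-(tosyloxy)pentyl]benzoate | COc1cccc(CCCCCOS(=O)(=O)c2ccc(C)cc2)c1C(=O)OC(C)(C)C
F6 | step 2 | (5-phenylpentyl)magnesium bromide | Br[Mg]CCCCCc1ccccc1
F7 | step 3 | 2-methoxy-6-(10-phenyldecyl)benzoic acid | COc1cccc(CCCCCCCCCCc2ccccc2)c1C(=O)O
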